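The ratio I start from is final product over partner charged, both counted against the substrate. In the north run, this very flask followed so far, the partner charge is 90.0% of the substrate, less than the substrate, so partner is the limiting reagent. Product reads 35% at the last reading, which gives each partner molecule charged a chance of 38.9% of ending as product. The south run, with less partner and the other charges the same, gives 41.5% as read, close to the north value.

in all of them: substrate 0.24 M; third reagent 0.216 M; gas 9.1 mM (held)
- north: partner 0.216 M; capture agent 0.24 M; the very flask that is asked about, followed so far
- south: partner 0.11 M; capture agent 0.24 M; run made earlier
- flask: partner 0.216 M; capture agent 0.240 M; time 10 min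

| run | time / min | intermediate B / % | product / % |
|---|---|---|---|
| north | 0.167 | 7 | 0 |
| north | 0.250 | 8 | 6 |
| north | 0.667 | 5 | 14 |
| north | 1.50 | 0 | 30 |
| north | 4.00 | 0 | 35 |
| south | 0.167 | 5 | 0 |
| south | 0.333 | 7 | 4 |
| south | 0.833 | 3 | 13 |
| south | 2.50 | 0 | 18 |
| south | 8.00 | 0 | 19 |

(scatter of a reading: 2 percentage points)

- when, up to 10 min, the flask holds most intermediate B
- the amount of intermediate B, in percent of the substrate charged, at that time

I draw the north curve from these. Intermediate B rises at a mean 0.419 /min of the charge up to the first reading, while product still reads 0%. Product overtakes intermediate B between 0.250 min and 0.667 min, climbing there at 0.192 /min. If the rest of the partner's share is lost at intermediate B, dividing by the chance gives 0.493 /min leaving intermediate B in total, more than its early rise. Across this stretch intermediate B falls 3 percentage points against a scatter of 2 points, so I place the top inside the stretch, at about 8% as read. Afterwards intermediate B reads 0% at 1.50 min, and product levels off.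

The forecast says “The maximum therefore lies early”: 0.27 min (0.16 min to 0.42 min) and 8.5% (6.5% to 11%).

The flask gives 8.56% at 0.401 min, when intermediate A still holds 33.2%, more than intermediate B. The chance also reckons the other way out, to trapped intermediate: 55.0% of the substrate should leave that way, and the trapped intermediate in the flask stands at 56.3% at 10.0 min.

    second reagent + intermediate A → intermediate B (k = 7.00 /M/s)
    intermediate B + capture agent → trapped intermediate (k = 0.600 /M/s)
    gas ⇌ second reagent, rate k3*(csat - [second reagent]) (kL = 1.60 /s)
    third reagent + intermediate B → product (k = 0.341 /M/s)
    substrate + partner → intermediate A (k = 0.531 /M/s)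

The chance as odds is 0.636. Scaling these inversely with capture agent, for a neighbour, the same flask with 0.14 M of capture agent, gives 1.09, so product of 47.0% of the substrate. That neighbour computes to 47.3%.

The readings are simulated for substances that don't exist; the scatter is artificial.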